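Assumption: (S)-pinocembrin, the natural (2S)-5,7-dihydroxyflavanone, is taken as a purchasable single enantiomer, and its C2 configuration is carried unchanged into the target.

## The problem

Sarmentosumin C (38) is a (2S)-5,7-dihydroxyflavanone with a fully substituted ring A. C8 carries a 2-hydroxybenzyl group, and C6 carries a CH2-linked chain of four phenol rings (rings 1 to 4, counted outward from C6) joined by three more CH2 bridges. In chain rings 1, 2 and 3 the inward CH2 is ortho and the outward CH2 para to the hydroxyl, and ring 4 is a 2-hydroxyphenyl end group. Acid-catalysed phenol benzylation gives ortho/para mixtures and over-alkylation, so each ring's pattern has to be fixed by construction. On ring A, C6 and C8 differ only in their neighbours (the chelated 5-OH versus the ring oxygen O1), and opening of ring C to the chalcone would both exchange them on reclosure and racemise C2. C2 is the only stereocentre. It is benzylic and β to the C4 carbonyl through O1, there is no second centre to direct it, and so it must be bought or set once and then kept away from base. Seven phenols, electron-rich diarylmethanes and the flavanone exclude strong base, strong Lewis acid and oxidants late in the route. The feature that opens the key step is chain ring 2: its oxygen-bearing carbon has the CH2 to ring 1 on the ortho carbon and the CH2 to ring 3 on the para carbon. This is the arrangement left when a 2-siloxycyclohexa-1,3-diene substituted at C1 adds to a terminal ynone and the adduct loses ethylene.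

## Retrosynthesis

**Protecting groups.** 38 is traced to 37, in which the chain oxygens of rings 1, 3 and 4, the 7-oxygen and the C8 benzyl oxygen are MOM ethers, ring 2 is a TBS ether and the chelated 5-OH is free. Six O–protecting-group bonds are cut. All six fall to acid, the one medium in which ring C stays closed and C2 stays fixed. The forward step needs only complete solvolysis.

**C8–CH2 bond.** 37 is cut between C8 and its benzylic carbon into the 8-iodide 32 and the benzylzinc chloride 36, which comes from chloride 35 and, through alcohol 34, from 2-hydroxybenzyl alcohol 33. The neighbouring choice, acid-promoted hydroxybenzylation at C8, would need Lewis acid and free phenols and would also alkylate the chain rings. A Negishi coupling is neutral and places the group only where the halogen sits. 32 comes from 31 by iodination of the last open ring A position.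

**C6–CH2 bond.** 31 is cut between C6 and the bridge carbon into the 6-iodide 29 and the chain benzylzinc chloride 30, made from chloride 26. Cutting on the other side of the CH2 would require a 2,4,6-trioxygenated benzyl halide on ring A, which is too labile to handle. 29 comes from 28 and this from (S)-pinocembrin 27, so the stereocentre is bought and ring C is never opened. The forward sequence asks that the chelated 5-OH steer the first iodination to C6, and that the coupling run without base.

**Ring 1 handle and the bridge carbonyl.** 26 goes back through alcohol 25 to the chain bromide 22, by way of aryllithium 23 and aldehyde 24, so the bromine ortho to the ring 1 oxygen becomes the C6 bridge carbon. 22 is the deoxygenated form of carbinol 21 and ketone 20. The carbonyl between rings 2 and 3 is what the key step leaves behind, and it must be removed without disturbing the aryl bromide or the acetals.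

**Ring 2 (key disconnection).** 20 is cut at two C–C bonds of ring 2, giving the 1-benzyl-2-siloxycyclohexa-1,3-diene 9 and the aryl ethynyl ketone 18, joined in the forward direction through the bicyclic adduct 19. Stepwise phenol benzylation would leave the ortho/para question open at ring 2. Here the pattern is dictated by the polarisation of both partners, and the two halves are of similar size. The forward reaction must be regioselective and must lose ethylene cleanly.

**The two partners.** 9 is the silyl dienol ether of enone 7 (through dienolate 8), and 7 arises from cyclohexenone 5 (through dienolate 6) and benzylic bromide 4. 18 comes from carbinol 17, which is the adduct of aldehyde 15 and ethynylmagnesium bromide 16. 15 comes from bromide 13 (through aryllithium 14), and 13 from Grignard reagent 12, bromide 11, 2-bromophenol 10 and again bromide 4. 4 is made from 3-bromo-4-hydroxybenzaldehyde 1 through 2 and 3. In 4 the CH2Br is para and the Br ortho to the oxygen, the pattern needed in both ring 1 and ring 3, so one building block serves twice.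

## Roads not taken

**Alternative 1:** Ring A would be cut at C6–C7 and C4a–C8a into a malonyl unit carrying the C8 benzyl group and an enone carrying the chain. In the forward step the lithium dienolate of the β-methoxy dienone A1 would be C-acylated twice by the malonyl dichloride A2 and so folded into the hexasubstituted chalcone A3.
- Merits: all six ring A substituents are placed by the fragments. The methyl ether marks the oxygen that must not become O1, so ring C can only close the right way. On ring A regiochemistry this road is better than the chosen one, which has to win the C6/C8 distinction by a directed halogenation.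
- Weak points: O-acylation and pyranone formation compete with double C-acylation by malonyl dichlorides. The whole chain would have to pass through enolate chemistry in A1. A3 is a di-ortho-substituted 2'-hydroxychalcone, for which enantioselective oxa-Michael closure is not dependable. A methyl ether next to the carbonyl and seven benzyl ethers must then be removed from a flavanone.
- Comparison: the chosen plan sets a purchased stereocentre and base-free late steps against the better regiocontrol. It also answers how the ortho,para-linked chain is made, which this road leaves open.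

**Alternative 2:** The C4–C4a bond of ring C would be cut. The lithium carboxylate of the (S)-aryloxy acid A4 would undergo bromine–lithium exchange with tert-butyllithium, and the C4a aryllithium would attack the carboxylate (Parham cyclisation) to give the hepta-MOM ether A5, one acid step from the target.
- Merits: C2 is set in a small fragment before ring closure. The bromine defines which oxygen is O1, so C6 and C8 cannot be exchanged, and no chalcone is ever formed. Its endgame is as short as the chosen one, and its ring A regiochemistry is more secure.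
- Weak points: the ether between a doubly ortho-substituted phenol and a secondary benzylic carbon is hindered and can lose configuration through a benzylic cation. tert-Butyllithium would meet seven MOM groups (directed lithiation), five doubly benzylic CH2 groups and a β-aryloxy carboxylate that can eliminate the phenoxide, all on the most advanced intermediate.
- Comparison: the chosen plan instead joins the large pieces with organozinc reagents and palladium, which tolerate all of these groups. The price is two halogenation/coupling rounds on ring A.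

**Alternative 3:** Ring A would be cut at C7–C8 and C4a–C8a. Heating the chain-bearing 3-ethoxycyclobutenone A6 with the siloxyalkyne A7 would give phenol A8 by electrocyclic opening to a vinylketene, [2+2] addition, a second four-electron opening and six-electron closure (Danheiser benzannulation).
- Merits: the three ring A oxygens emerge differentiated (free OH, silyl ether, ethyl ether) and the two benzyl groups are placed without ambiguity. In regiocontrol it is again superior.
- Weak points: A6 requires alkylating a cyclobutenone with the entire chain. A8 still lacks C4. The acyl group must then be forced into the last, most crowded position, ring C closed enantioselectively from a chalcone, and an ethyl ether cleaved beside the flavanone.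
- Comparison: this road is longer and leaves the stereocentre unsolved. The chosen plan accepts a less elegant ring A sequence in return for a stereocentre that is never at risk and a chain whose substitution pattern is fixed by a cycloaddition.

Key step: step 11

## Route

Step 1
Reactants: 1 3-bromo-4-hydroxybenzaldehyde
Product: 2 3-bromo-4-(methoxymethoxy)benzaldehyde
Conditions: MOMCl, i-Pr2NEt, CH2Cl2, 0 °C → rt
Reagents that add atoms: chloromethyl methyl ether (MOMCl), COCCl
Why: O-alkylation of the acidic phenol gives the MOM acetal, which withstands amide bases, organolithium and Grignard reagents and heat and is removed in the final acid step.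

Step 2
Reactants: 2 3-bromo-4-(methoxymethoxy)benzaldehyde
Product: 3 [3-bromo-4-(methoxymethoxy)phenyl]methanol
Conditions: NaBH4, MeOH, 0 °C
Reagents that add atoms: none
Why: Borohydride reduction of an aryl aldehyde; the aryl bromide and the acetal are inert.

Step 3
Reactants: 3 [3-bromo-4-(methoxymethoxy)phenyl]methanol
Product: 4 2-bromo-4-(bromomethyl)-1-(methoxymethoxy)benzene
Conditions: CBr4, PPh3, CH2Cl2, 0 °C
Reagents that add atoms: tetrabromomethane, BrC(Br)(Br)Br
Why: Appel bromination is neutral, so the acid-labile MOM group survives; the reactive para-alkoxybenzyl bromide is used without storage.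

Step 4
Reactants: 5 cyclohex-2-en-1-one; 4 2-bromo-4-(bromomethyl)-1-(methoxymethoxy)benzene
Product: 7 (±)-6-[3-bromo-4-(methoxymethoxy)benzyl]cyclohex-2-en-1-one, via lithium cyclohexa-1,5-dien-1-olate 6 (not isolated)
Conditions: LiN(i-Pr)2, THF, −78 °C; then 4, DMPU, −78 → −30 °C
Reagents that add atoms: none
Why: Kinetic α′-deprotonation gives the cross-conjugated dienolate, which is C-alkylated at C6 by the benzylic bromide (SN2 enolate alkylation); the new stereocentre is racemic and is erased in step 5.

Step 5
Reactants: 7 (±)-6-[3-bromo-4-(methoxymethoxy)benzyl]cyclohex-2-en-1-one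
Product: 9 tert-butyl({2-[3-bromo-4-(methoxymethoxy)benzyl]cyclohexa-1,5-dien-1-yl}oxy)dimethylsilane, via lithium dienolate 8 (not isolated)
Conditions: LiN(i-Pr)2, THF, −78 °C; then TBSCl, DMPU, −78 °C → rt; non-aqueous work-up
Reagents that add atoms: tert-butyldimethylsilyl chloride (TBSCl), CC(C)(C)[Si](C)(C)Cl
Why: A second kinetic deprotonation at C6 (α′, not the γ-CH2) and O-silylation give the 1-benzyl-2-siloxycyclohexa-1,3-diene; the TBS group makes the dienol ether robust enough to handle.

Step 6
Reactants: 10 2-bromophenol
Product: 11 1-bromo-2-(methoxymethoxy)benzene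
Conditions: MOMCl, i-Pr2NEt, CH2Cl2, 0 °C → rt
Reagents that add atoms: chloromethyl methyl ether (MOMCl), COCCl
Why: Standard MOM protection of a phenol; it masks the ring 4 oxygen for the Grignard step.

Step 7
Reactants: 11 1-bromo-2-(methoxymethoxy)benzene; 4 2-bromo-4-(bromomethyl)-1-(methoxymethoxy)benzene
Product: 13 2-bromo-1-(methoxymethoxy)-4-[2-(methoxymethoxy)benzyl]benzene, via 2-(methoxymethoxy)phenylmagnesium bromide 12 (not isolated)
Conditions: Mg, THF, 45 °C; then 4, CuI (5 mol %), THF, −20 °C → rt
Reagents that add atoms: none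
Why: Magnesium insertion followed by CuI-catalysed coupling of the aryl Grignard reagent with the benzylic bromide (Kumada-type alkylation) forms the ring 3–ring 4 bridge; the aryl C–Br bond of 4 does not react with the Grignard reagent under these conditions.

Step 8
Reactants: 13 2-bromo-1-(methoxymethoxy)-4-[2-(methoxymethoxy)benzyl]benzene
Product: 15 2-(methoxymethoxy)-5-[2-(methoxymethoxy)benzyl]benzaldehyde, via aryllithium 14 (not isolated)
Conditions: n-BuLi, THF, −78 °C; then DMF, −78 → 0 °C; H2O
Reagents that add atoms: N,N-dimethylformamide, CN(C)C=O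
Why: Bromine–lithium exchange at −78 °C is faster than ortho- or benzylic deprotonation, and DMF formylates the aryllithium.

Step 9
Reactants: 15 2-(methoxymethoxy)-5-[2-(methoxymethoxy)benzyl]benzaldehyde; 16 ethynylmagnesium bromide
Product: 17 (±)-1-{2-(methoxymethoxy)-5-[2-(methoxymethoxy)benzyl]phenyl}prop-2-yn-1-ol
Conditions: HC≡CMgBr, THF, 0 °C; aq. NH4Cl
Reagents that add atoms: none
Why: Grignard 1,2-addition to the aldehyde; the carbinol centre is racemic and is removed by oxidation in step 10.

Step 10
Reactants: 17 (±)-1-{2-(methoxymethoxy)-5-[2-(methoxymethoxy)benzyl]phenyl}prop-2-yn-1-ol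
Product: 18 1-{2-(methoxymethoxy)-5-[2-(methoxymethoxy)benzyl]phenyl}prop-2-yn-1-one
Conditions: MnO2, CH2Cl2, rt
Reagents that add atoms: none
Why: MnO2 oxidises the benzylic–propargylic alcohol under neutral conditions and leaves the terminal alkyne and the acetals alone; the ynone is used fresh.

Step 11
Reactants: 9 tert-butyl({2-[3-bromo-4-(methoxymethoxy)benzyl]cyclohexa-1,5-dien-1-yl}oxy)dimethylsilane; 18 1-{2-(methoxymethoxy)-5-[2-(methoxymethoxy)benzyl]phenyl}prop-2-yn-1-one
Product: 20 {3-[3-bromo-4-(methoxymethoxy)benzyl]-4-[(tert-butyldimethylsilyl)oxy]phenyl}{2-(methoxymethoxy)-5-[2-(methoxymethoxy)benzyl]phenyl}methanone, via bicyclo[2.2.2]octadiene cycloadduct 19 (not isolated)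
Conditions: 9 (1.5 equiv), mesitylene, 2,6-di-tert-butyl-4-methylphenol (cat.), sealed tube, 110 °C, then 180 °C
Reagents that add atoms: none
Why: Normal-electron-demand [4+2] cycloaddition of the electron-rich siloxydiene 9 to the electron-poor terminal ynone 18 gives the bicyclo[2.2.2]octa-2,5-diene 19, which on further heating undergoes a retro-[4+2] reaction that expels its saturated two-carbon bridge as ethylene and leaves ring 2 aromatic. The closest known reaction type is the Alder–Rickert synthesis of 4-siloxyaryl ketones and esters from 2-siloxycyclohexa-1,3-dienes and acetylenic ketones or propiolates. Ring 2 is closed by a concerted suprafacial six-electron cycloaddition that forms two C–C bonds (diene C1 to the ynone CH, diene C4 to the acyl-bearing carbon), and the cycloreversion then turns the bridged ring into the benzene ring. The two bridgehead centres of 19 are formed racemic and vanish on aromatisation, so no stereocentre has to be controlled. The selectivity needed is regiochemical: the siloxy group at C2 puts the largest HOMO coefficient on C1, the benzyl-bearing terminus, and the carbonyl puts the largest LUMO coefficient on the unsubstituted alkyne carbon, so these two bond and the aroyl group ends para to the siloxy carbon with the benzyl group ortho; sterics act the same way, because the substituted diene terminus meets the alkyne CH. Holding at 110 °C until the ynone is consumed before raising the temperature keeps the diene from isomerising by 1,5-hydrogen shifts, and the neutral medium leaves the MOM acetals, the aryl bromide and the silyl ether untouched.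

Step 12
Reactants: 20 {3-[3-bromo-4-(methoxymethoxy)benzyl]-4-[(tert-butyldimethylsilyl)oxy]phenyl}{2-(methoxymethoxy)-5-[2-(methoxymethoxy)benzyl]phenyl}methanone
Product: 21 (±)-{3-[3-bromo-4-(methoxymethoxy)benzyl]-4-[(tert-butyldimethylsilyl)oxy]phenyl}{2-(methoxymethoxy)-5-[2-(methoxymethoxy)benzyl]phenyl}methanol
Conditions: i-Bu2AlH, CH2Cl2, −78 °C; aq. potassium sodium tartrate
Reagents that add atoms: none
Why: Hydride reduction of the diaryl ketone; the non-basic aluminium hydride is preferred to borohydride in alcohol because the aryl silyl ether para to the carbonyl is labile to alkoxide, and the racemic carbinol centre is removed in step 13.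

Step 13
Reactants: 21 (±)-{3-[3-bromo-4-(methoxymethoxy)benzyl]-4-[(tert-butyldimethylsilyl)oxy]phenyl}{2-(methoxymethoxy)-5-[2-(methoxymethoxy)benzyl]phenyl}methanol
Product: 22 {2-[3-bromo-4-(methoxymethoxy)benzyl]-4-{2-(methoxymethoxy)-5-[2-(methoxymethoxy)benzyl]benzyl}phenoxy}(tert-butyl)dimethylsilane (four-ring chain bromide)
Conditions: Et3SiH (3 equiv), CF3CO2H (3 equiv), CH2Cl2, −20 → 0 °C
Reagents that add atoms: none
Why: Ionic hydrogenation: the carbinol ionises under dilute acid because the cation is stabilised by the para-siloxy ring and the ortho-alkoxy ring, and the silane delivers hydride; low temperature and little acid are chosen to spare the MOM acetals.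

Step 14
Reactants: 22 four-ring chain bromide
Product: 25 (5-{2-[(tert-butyldimethylsilyl)oxy]-5-{2-(methoxymethoxy)-5-[2-(methoxymethoxy)benzyl]benzyl}benzyl}-2-(methoxymethoxy)phenyl)methanol, via chain aryllithium 23 (not isolated), via chain aldehyde 24 (not isolated)
Conditions: n-BuLi, THF, −78 °C; DMF, −78 → 0 °C; then MeOH, NaBH4, 0 °C
Reagents that add atoms: N,N-dimethylformamide, CN(C)C=O
Why: Bromine–lithium exchange at −78 °C outruns deprotonation of the diarylmethane CH2 groups, DMF formylates the aryllithium and borohydride reduces the aldehyde in the same flask, turning the ring 1 bromine into the future C6 bridge carbon.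

Step 15
Reactants: 25 chain benzylic alcohol
Product: 26 tert-butyl{2-[3-(chloromethyl)-4-(methoxymethoxy)benzyl]-4-{2-(methoxymethoxy)-5-[2-(methoxymethoxy)benzyl]benzyl}phenoxy}dimethylsilane (chain benzylic chloride)
Conditions: PPh3, N-chlorosuccinimide, THF, 0 °C → rt
Reagents that add atoms: N-chlorosuccinimide, O=C1CCC(=O)N1Cl
Why: Appel-type chlorination of a primary benzylic alcohol under neutral conditions that leave MOM and silyl ethers intact.

Step 16
Reactants: 27 (S)-pinocembrin, (2S)-5,7-dihydroxy-2-phenylchroman-4-one
Product: 28 (2S)-5-hydroxy-7-(methoxymethoxy)-2-phenylchroman-4-one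
Conditions: MOMCl (1.1 equiv), i-Pr2NEt, CH2Cl2, 0 °C
Reagents that add atoms: chloromethyl methyl ether (MOMCl), COCCl
Why: The unchelated, more acidic 7-OH is alkylated selectively while the hydrogen-bonded 5-OH stays free; a weak amine base at 0 °C does not trigger retro-oxa-Michael opening, so C2 keeps its S configuration.

Step 17
Reactants: 28 (2S)-5-hydroxy-7-(methoxymethoxy)-2-phenylchroman-4-one
Product: 29 (2S)-5-hydroxy-6-iodo-7-(methoxymethoxy)-2-phenylchroman-4-one
Conditions: N-iodosuccinimide (1.0 equiv), DMF, 0 °C → rt, dark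
Reagents that add atoms: N-iodosuccinimide, O=C1CCC(=O)N1I
Why: Electrophilic aromatic iodination under neutral conditions; with a free chelated 5-OH and an ether at O7 the halogen is expected at C6, ortho to the 5-OH, as is known for 5-hydroxy-7-alkoxyflavones.

Step 18
Reactants: 26 chain benzylic chloride; 29 (2S)-5-hydroxy-6-iodo-7-(methoxymethoxy)-2-phenylchroman-4-one
Product: 31 (2S)-6-(5-{2-[(tert-butyldimethylsilyl)oxy]-5-{2-(methoxymethoxy)-5-[2-(methoxymethoxy)benzyl]benzyl}benzyl}-2-(methoxymethoxy)benzyl)-5-hydroxy-7-(methoxymethoxy)-2-phenylchroman-4-one, via chain benzylzinc chloride 30 (not isolated)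
Conditions: 26, Zn dust, LiCl, THF, 25 °C; then slow addition to 29, Pd(OAc)2 (3 mol %), SPhos (6 mol %), THF, 25 → 40 °C
Reagents that add atoms: none
Why: Zinc insertion into the benzylic chloride and Negishi coupling catalysed by zerovalent palladium with a bulky biarylphosphine, which handles doubly ortho-substituted aryl iodides; benzylzinc reagents tolerate the ketone and the chelated phenol and are not basic enough to open ring C, so C2 is untouched.

Step 19
Reactants: 31 (2S)-6-(chain-methyl)-5-hydroxy-7-(methoxymethoxy)-2-phenylchroman-4-one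
Product: 32 (2S)-6-(5-{2-[(tert-butyldimethylsilyl)oxy]-5-{2-(methoxymethoxy)-5-[2-(methoxymethoxy)benzyl]benzyl}benzyl}-2-(methoxymethoxy)benzyl)-5-hydroxy-8-iodo-7-(methoxymethoxy)-2-phenylchroman-4-one
Conditions: N-iodosuccinimide (1.1 equiv), DMF, 0 °C → rt, dark
Reagents that add atoms: N-iodosuccinimide, O=C1CCC(=O)N1I
Why: C8 is the only open position of ring A and is para to the free 5-OH, whereas the chain rings are aryl ethers that do not react with N-iodosuccinimide without acid.

Step 20
Reactants: 33 2-hydroxybenzyl alcohol
Product: 34 [2-(methoxymethoxy)phenyl]methanol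
Conditions: MOMCl, K2CO3, acetone, 0 °C → rt
Reagents that add atoms: chloromethyl methyl ether (MOMCl), COCCl
Why: Carbonate deprotonates only the phenol, so the phenoxide is alkylated and the benzylic alcohol is left free.

Step 21
Reactants: 34 [2-(methoxymethoxy)phenyl]methanol
Product: 35 1-(chloromethyl)-2-(methoxymethoxy)benzene
Conditions: PPh3, N-chlorosuccinimide, THF, 0 °C → rt
Reagents that add atoms: N-chlorosuccinimide, O=C1CCC(=O)N1Cl
Why: Appel-type chlorination as in step 15.

Step 22
Reactants: 32 (2S)-8-iodo compound; 35 1-(chloromethyl)-2-(methoxymethoxy)benzene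
Product: 37 (2S)-6-(5-{2-[(tert-butyldimethylsilyl)oxy]-5-{2-(methoxymethoxy)-5-[2-(methoxymethoxy)benzyl]benzyl}benzyl}-2-(methoxymethoxy)benzyl)-5-hydroxy-7-(methoxymethoxy)-8-[2-(methoxymethoxy)benzyl]-2-phenylchroman-4-one, via 2-(methoxymethoxy)benzylzinc chloride 36 (not isolated)
Conditions: 35, Zn dust, LiCl, THF, 25 °C; then 32, Pd(OAc)2 (5 mol %), SPhos (10 mol %), THF, 40 °C, 36 in excess
Reagents that add atoms: none
Why: A second Negishi coupling of the same type as step 18; the small zinc reagent can be used in excess to drive the hindered C8 iodide to completion under neutral conditions.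

Step 23
Reactants: 37 protected sarmentosumin C
Product: 38 sarmentosumin C, (2S)-5,7-dihydroxy-6-(2-hydroxy-5-{2-hydroxy-5-[2-hydroxy-5-(2-hydroxybenzyl)benzyl]benzyl}benzyl)-8-(2-hydroxybenzyl)-2-phenylchroman-4-one
Conditions: HCl (3 M), MeOH/THF, 40 °C
Reagents that add atoms: none
Why: Acid-catalysed acetal methanolysis removes the five MOM groups and acid solvolysis removes the aryl silyl ether; flavanones keep ring C closed and C2 fixed under acid at this temperature, and methanol traps the formaldehyde equivalents as dimethoxymethane.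

## Compound list

1 | 3-bromo-4-hydroxybenzaldehyde | O=Cc1ccc(O)c(Br)c1 | starting material
2 | 3-bromo-4-(methoxymethoxy)benzaldehyde | COCOc1ccc(C=O)cc1Br | intermediate
3 | [3-bromo-4-(methoxymethoxy)phenyl]methanol | COCOc1ccc(CO)cc1Br | intermediate
4 | 2-bromo-4-(bromomethyl)-1-(methoxymethoxy)benzene | COCOc1ccc(CBr)cc1Br | intermediate
5 | cyclohex-2-en-1-one | O=C1C=CCCC1 | starting material
6 | lithium cyclohexa-1,5-dien-1-olate | [Li]OC1=CCCC=C1 | intermediate (not isolated)
7 | (±)-6-[3-bromo-4-(methoxymethoxy)benzyl]cyclohex-2-en-1-one | COCOc1ccc(CC2CCC=CC2=O)cc1Br | intermediate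
8 | lithium 2-[3-bromo-4-(methoxymethoxy)benzyl]cyclohexa-1,5-dien-1-olate | COCOc1ccc(CC2=C(O[Li])C=CCC2)cc1Br | intermediate (not isolated)
9 | tert-butyl({2-[3-bromo-4-(methoxymethoxy)benzyl]cyclohexa-1,5-dien-1-yl}oxy)dimethylsilane | COCOc1ccc(CC2=C(O[Si](C)(C)C(C)(C)C)C=CCC2)cc1Br | intermediate
10 | 2-bromophenol | Oc1ccccc1Br | starting material
11 | 1-bromo-2-(methoxymethoxy)benzene | COCOc1ccccc1Br | intermediate
12 | 2-(methoxymethoxy)phenylmagnesium bromide | COCOc1ccccc1[Mg]Br | intermediate (not isolated)
13 | 2-bromo-1-(methoxymethoxy)-4-[2-(methoxymethoxy)benzyl]benzene | COCOc1ccc(Cc2ccccc2OCOC)cc1Br | intermediate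
14 | {2-(methoxymethoxy)-5-[2-(methoxymethoxy)benzyl]phenyl}lithium | COCOc1ccc(Cc2ccccc2OCOC)cc1[Li] | intermediate (not isolated)
15 | 2-(methoxymethoxy)-5-[2-(methoxymethoxy)benzyl]benzaldehyde | COCOc1ccc(Cc2ccccc2OCOC)cc1C=O | intermediate
16 | ethynylmagnesium bromide | C#C[Mg]Br | starting material
17 | (±)-1-{2-(methoxymethoxy)-5-[2-(methoxymethoxy)benzyl]phenyl}prop-2-yn-1-ol | COCOc1ccc(Cc2ccccc2OCOC)cc1C(O)C#C | intermediate
18 | 1-{2-(methoxymethoxy)-5-[2-(methoxymethoxy)benzyl]phenyl}prop-2-yn-1-one | C#CC(=O)c1cc(Cc2ccccc2OCOC)ccc1OCOC | intermediate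
19 | (±)-{4-[3-bromo-4-(methoxymethoxy)benzyl]-5-[(tert-butyldimethylsilyl)oxy]bicyclo[2.2.2]octa-2,5-dien-2-yl}{2-(methoxymethoxy)-5-[2-(methoxymethoxy)benzyl]phenyl}methanone | COCOc1ccc(CC23CCC(C=C2O[Si](C)(C)C(C)(C)C)C(C(=O)c2cc(Cc4ccccc4OCOC)ccc2OCOC)=C3)cc1Br | intermediate (not isolated)
20 | {3-[3-bromo-4-(methoxymethoxy)benzyl]-4-[(tert-butyldimethylsilyl)oxy]phenyl}{2-(methoxymethoxy)-5-[2-(methoxymethoxy)benzyl]phenyl}methanone | COCOc1ccc(Cc2cc(ccc2O[Si](C)(C)C(C)(C)C)C(=O)c2cc(Cc3ccccc3OCOC)ccc2OCOC)cc1Br | intermediate
21 | (±)-{3-[3-bromo-4-(methoxymethoxy)benzyl]-4-[(tert-butyldimethylsilyl)oxy]phenyl}{2-(methoxymethoxy)-5-[2-(methoxymethoxy)benzyl]phenyl}methanol | COCOc1ccc(Cc2cc(ccc2O[Si](C)(C)C(C)(C)C)C(O)c2cc(Cc3ccccc3OCOC)ccc2OCOC)cc1Br | intermediate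
22 | {2-[3-bromo-4-(methoxymethoxy)benzyl]-4-{2-(methoxymethoxy)-5-[2-(methoxymethoxy)benzyl]benzyl}phenoxy}(tert-butyl)dimethylsilane (four-ring chain bromide) | COCOc1ccc(Cc2cc(Cc3cc(Cc4ccccc4OCOC)ccc3OCOC)ccc2O[Si](C)(C)C(C)(C)C)cc1Br | intermediate
23 | chain aryllithium (22 with Li in place of Br) | COCOc1ccc(Cc2cc(Cc3cc(Cc4ccccc4OCOC)ccc3OCOC)ccc2O[Si](C)(C)C(C)(C)C)cc1[Li] | intermediate (not isolated)
24 | 5-{2-[(tert-butyldimethylsilyl)oxy]-5-{2-(methoxymethoxy)-5-[2-(methoxymethoxy)benzyl]benzyl}benzyl}-2-(methoxymethoxy)benzaldehyde | COCOc1ccc(Cc2cc(Cc3cc(Cc4ccccc4OCOC)ccc3OCOC)ccc2O[Si](C)(C)C(C)(C)C)cc1C=O | intermediate (not isolated)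
25 | (5-{2-[(tert-butyldimethylsilyl)oxy]-5-{2-(methoxymethoxy)-5-[2-(methoxymethoxy)benzyl]benzyl}benzyl}-2-(methoxymethoxy)phenyl)methanol | COCOc1ccc(Cc2cc(Cc3cc(Cc4ccccc4OCOC)ccc3OCOC)ccc2O[Si](C)(C)C(C)(C)C)cc1CO | intermediate
26 | tert-butyl{2-[3-(chloromethyl)-4-(methoxymethoxy)benzyl]-4-{2-(methoxymethoxy)-5-[2-(methoxymethoxy)benzyl]benzyl}phenoxy}dimethylsilane | COCOc1ccc(Cc2cc(Cc3cc(Cc4ccccc4OCOC)ccc3OCOC)ccc2O[Si](C)(C)C(C)(C)C)cc1CCl | intermediate
27 | (S)-pinocembrin, (2S)-5,7-dihydroxy-2-phenylchroman-4-one | O=C1C[C@@H](c2ccccc2)Oc2cc(O)cc(O)c21 | starting material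
28 | (2S)-5-hydroxy-7-(methoxymethoxy)-2-phenylchroman-4-one | O=C1C[C@@H](c2ccccc2)Oc2cc(OCOC)cc(O)c21 | intermediate
29 | (2S)-5-hydroxy-6-iodo-7-(methoxymethoxy)-2-phenylchroman-4-one | O=C1C[C@@H](c2ccccc2)Oc2cc(OCOC)c(I)c(O)c21 | intermediate
30 | chain benzylzinc chloride (26 with ZnCl in place of Cl) | COCOc1ccc(Cc2cc(Cc3cc(Cc4ccccc4OCOC)ccc3OCOC)ccc2O[Si](C)(C)C(C)(C)C)cc1C[Zn]Cl | intermediate (not isolated)
31 | (2S)-6-(5-{2-[(tert-butyldimethylsilyl)oxy]-5-{2-(methoxymethoxy)-5-[2-(methoxymethoxy)benzyl]benzyl}benzyl}-2-(methoxymethoxy)benzyl)-5-hydroxy-7-(methoxymethoxy)-2-phenylchroman-4-one | O=C1C[C@@H](c2ccccc2)Oc2cc(OCOC)c(Cc3cc(Cc4cc(Cc5cc(Cc6ccccc6OCOC)ccc5OCOC)ccc4O[Si](C)(C)C(C)(C)C)ccc3OCOC)c(O)c21 | intermediate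
32 | 8-iodo derivative of 31, (2S) | O=C1C[C@@H](c2ccccc2)Oc2c(I)c(OCOC)c(Cc3cc(Cc4cc(Cc5cc(Cc6ccccc6OCOC)ccc5OCOC)ccc4O[Si](C)(C)C(C)(C)C)ccc3OCOC)c(O)c21 | intermediate
33 | 2-hydroxybenzyl alcohol | OCc1ccccc1O | starting material
34 | [2-(methoxymethoxy)phenyl]methanol | COCOc1ccccc1CO | intermediate
35 | 1-(chloromethyl)-2-(methoxymethoxy)benzene | COCOc1ccccc1CCl | intermediate
36 | 2-(methoxymethoxy)benzylzinc chloride | COCOc1ccccc1C[Zn]Cl | intermediate (not isolated)
37 | 8-[2-(methoxymethoxy)benzyl] derivative of 31, (2S) (protected sarmentosumin C) | O=C1C[C@@H](c2ccccc2)Oc2c(Cc3ccccc3OCOC)c(OCOC)c(Cc3cc(Cc4cc(Cc5cc(Cc6ccccc6OCOC)ccc5OCOC)ccc4O[Si](C)(C)C(C)(C)C)ccc3OCOC)c(O)c21 | intermediate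
38 | sarmentosumin C, (2S)-5,7-dihydroxy-6-(2-hydroxy-5-{2-hydroxy-5-[2-hydroxy-5-(2-hydroxybenzyl)benzyl]benzyl}benzyl)-8-(2-hydroxybenzyl)-2-phenylchroman-4-one | O=C1C[C@@H](c2ccccc2)Oc2c(Cc3ccccc3O)c(O)c(Cc3cc(Cc4cc(Cc5cc(Cc6ccccc6O)ccc5O)ccc4O)ccc3O)c(O)c21 | target

## Step count and least certain steps

Total: 23 steps. Longest linear sequence: 16 steps (1, 2, 3, 7, 8, 9, 10, 11, 12, 13, 14, 15, 18, 19, 22, 23).

**Step 11 (key step).** The terminal ynone may polymerise before it is trapped. The diene may lose its regiochemical identity through 1,5-hydrogen shifts or hydrolysis of the silyl enol ether. The adduct may also resist loss of ethylene at a temperature the ynone survives. The fallback sets out from 9 and replaces 18 by methyl propiolate, a smaller and more robust dienophile of the same polarisation. The Alder–Rickert sequence then passes through the bicyclic adduct F1 to the ring 2 benzoate F2. F2 is converted with N,O-dimethylhydroxylamine hydrochloride and i-PrMgCl into the Weinreb amide F3, and F3 is acylated by aryllithium 14 (made from 13 as in step 8). The route is rejoined at ketone 20. Ring 2 is still made by the cycloaddition, but its bond to the bridging carbonyl carbon of rings 2 and 3 no longer depends on the sensitive ynone.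

**Step 13.** The acid may strip MOM groups, and the benzhydryl cation may alkylate the electron-rich rings instead of taking hydride. The fallback sets out from 21 and avoids acid. MsCl and Et3N convert the carbinol into the benzhydryl chloride F4, and LiBHEt3 displaces the chloride by hydride at low temperature. The route is rejoined at 22.

**Step 17.** Iodination may occur at C8 instead of, or as well as, C6, since the directing effect of the chelated 5-OH is carried over from flavones to a flavanone. Over-iodination is also possible. The fallback sets out from 28 and uses the other regioisomer productively by inverting the order of the two couplings. The 8-iodide F5 is coupled with zinc reagent 36 to give the 8-benzyl compound F6. This is iodinated at the remaining position to give the 6-iodide F7, and F7 is coupled with chain zinc reagent 30. The route is rejoined at 37. Either outcome of the iodination therefore leads to the same protected target.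

**Step 18.** The chelated 5-OH may protonate the valuable benzylzinc reagent. Oxidative addition at the doubly ortho-substituted C–I bond may be slow. Homocoupling of the zinc reagent or reduction of the iodide may take over. The fallback sets out from 26 and 29 and joins the two electrophiles directly by nickel-catalysed reductive cross-coupling (NiBr2, 4,4′-di-tert-butyl-2,2′-bipyridine, Zn dust, N,N-dimethylacetamide), without a preformed organozinc reagent. It comes back at 31 and makes no new compound.

## Further compounds

F1 | step 11 | (±)-methyl 4-[3-bromo-4-(methoxymethoxy)benzyl]-5-[(tert-butyldimethylsilyl)oxy]bicyclo[2.2.2]octa-2,5-diene-2-carboxylate | COCOc1ccc(CC23CCC(C=C2O[Si](C)(C)C(C)(C)C)C(C(=O)OC)=C3)cc1Br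
F2 | step 11 | methyl 3-[3-bromo-4-(methoxymethoxy)benzyl]-4-[(tert-butyldimethylsilyl)oxy]benzoate | COCOc1ccc(Cc2cc(C(=O)OC)ccc2O[Si](C)(C)C(C)(C)C)cc1Br
F3 | step 11 | 3-[3-bromo-4-(methoxymethoxy)benzyl]-4-[(tert-butyldimethylsilyl)oxy]-N-methoxy-N-methylbenzamide | COCOc1ccc(Cc2cc(C(=O)N(C)OC)ccc2O[Si](C)(C)C(C)(C)C)cc1Br
F4 | step 13 | (±)-{2-[3-bromo-4-(methoxymethoxy)benzyl]-4-(chloro{2-(methoxymethoxy)-5-[2-(methoxymethoxy)benzyl]phenyl}methyl)phenoxy}(tert-butyl)dimethylsilane | COCOc1ccc(Cc2cc(ccc2O[Si](C)(C)C(C)(C)C)C(Cl)c2cc(Cc3ccccc3OCOC)ccc2OCOC)cc1Br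
F5 | step 17 | (2S)-5-hydroxy-8-iodo-7-(methoxymethoxy)-2-phenylchroman-4-one | O=C1C[C@@H](c2ccccc2)Oc2c(I)c(OCOC)cc(O)c21
F6 | step 17 | (2S)-5-hydroxy-7-(methoxymethoxy)-8-[2-(methoxymethoxy)benzyl]-2-phenylchroman-4-one | O=C1C[C@@H](c2ccccc2)Oc2c(Cc3ccccc3OCOC)c(OCOC)cc(O)c21
F7 | step 17 | (2S)-5-hydroxy-6-iodo-7-(methoxymethoxy)-8-[2-(methoxymethoxy)benzyl]-2-phenylchroman-4-one | O=C1C[C@@H](c2ccccc2)Oc2c(Cc3ccccc3OCOC)c(OCOC)c(I)c(O)c21
F0 | step 18 | none | none
A1 | alternative 1 | (1E)-5-methoxy-1-phenyl-7-(tetra-O-benzyl chain ring 1)hepta-1,4-dien-3-one | COC(CCc1cc(Cc2cc(Cc3cc(Cc4ccccc4OCc4ccccc4)ccc3OCc3ccccc3)ccc2OCc2ccccc2)ccc1OCc1ccccc1)=CC(=O)/C=C/c1ccccc1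
A2 | alternative 1 | 2-[2-(benzyloxy)benzyl]malonyl dichloride | O=C(Cl)C(Cc1ccccc1OCc1ccccc1)C(=O)Cl
A3 | alternative 1 | (E)-2',4'-dihydroxy-6'-methoxy-3'-[2-(benzyloxy)benzyl]-5'-(tetra-O-benzyl chain methyl)chalcone | COc1c(C(=O)/C=C/c2ccccc2)c(O)c(Cc2ccccc2OCc2ccccc2)c(O)c1Cc1cc(Cc2cc(Cc3cc(Cc4ccccc4OCc4ccccc4)ccc3OCc3ccccc3)ccc2OCc2ccccc2)ccc1OCc1ccccc1
A4 | alternative 2 | (3S)-3-{2-bromo-3,5-bis(methoxymethoxy)-6-[2-(methoxymethoxy)benzyl]-4-(tetra-O-MOM chain methyl)phenoxy}-3-phenylpropanoic acid | OC(=O)C[C@@H](c1ccccc1)Oc1c(Br)c(OCOC)c(Cc2cc(Cc3cc(Cc4cc(Cc5ccccc5OCOC)ccc4OCOC)ccc3OCOC)ccc2OCOC)c(OCOC)c1Cc1ccccc1OCOC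
A5 | alternative 2 | hepta(methoxymethyl) ether of (S)-sarmentosumin C | O=C1C[C@@H](c2ccccc2)Oc2c(Cc3ccccc3OCOC)c(OCOC)c(Cc3cc(Cc4cc(Cc5cc(Cc6ccccc6OCOC)ccc5OCOC)ccc4OCOC)ccc3OCOC)c(OCOC)c21
A6 | alternative 3 | 3-ethoxy-4-(tetra-O-MOM chain methyl)cyclobut-2-en-1-one | CCOC1=CC(=O)C1Cc1cc(Cc2cc(Cc3cc(Cc4ccccc4OCOC)ccc3OCOC)ccc2OCOC)ccc1OCOC
A7 | alternative 3 | triisopropyl({3-[2-(methoxymethoxy)phenyl]prop-1-yn-1-yl}oxy)silane | COCOc1ccccc1CC#CO[Si](C(C)C)(C(C)C)C(C)C
A8 | alternative 3 | 2-(tetra-O-MOM chain methyl)-3-ethoxy-6-[2-(methoxymethoxy)benzyl]-5-(triisopropylsiloxy)phenol | CCOc1cc(O[Si](C(C)C)(C(C)C)C(C)C)c(Cc2ccccc2OCOC)c(O)c1Cc1cc(Cc2cc(Cc3cc(Cc4ccccc4OCOC)ccc3OCOC)ccc2OCOC)ccc1OCOC
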